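Of the 3 questions, one asks for a choice between spring and summer, and the others ask for the chain length in each flask.

| flask | free monomer | initiator | impurity | remark | time |
|---|---|---|---|---|---|
| Sunday's | 0.25 M | 2.4 mM | 0.84 mM | run made earlier |  |
| Saturday's | 0.25 M | 5.9 mM | 0.84 mM | run made earlier |  |
| spring | 0.25 M | 1.8 mM | 0.84 mM |  | 12 min |
| summer | 0.25 M | 4.0 mM | 0.84 mM |  | 12 min |

| run | time / min | monomer in chains / % | free monomer / % |
|---|---|---|---|
| Sunday's | 0.833 | 10 | 92 |
| Sunday's | 2.00 | 24 | 76 |
| Sunday's | 4.00 | 44 | 52 |
| Sunday's | 6.00 | 58 | 41 |
| Sunday's | 8.00 | 69 | 28 |
| Saturday's | 1.50 | 46 | 54 |
| Saturday's | 3.00 | 73 | 28 |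
| Saturday's | 5.00 | 95 | 13 |
| Saturday's | 6.00 | 90 | 6 |
| Saturday's | 8.00 | 96 | 4 |

(each reading ± 2 percentage points)

- which of the two ends with the longer chains by the average number of monomer units in a chain (chains begun, living or dead) ("neither" if they lie within 10%) (spring / summer / neither)
- average number of monomer units in a chain (chains begun, living or dead) at the end, spring
- average number of monomer units in a chain (chains begun, living or dead) at the end, summer

- the average divides the monomer in chains by the number of chains begun, living and dead together
- the numbers in the tables scatter by 2 percentage points (one standard deviation)
- the earlier runs do not show the number of chains; that part of a forecast is a guess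

A length is the monomer in chains divided by the chains begun, so each flask needs a top and a bottom. The top can be read from the runs. On a logarithmic scale free monomer falls in a straight line, pseudo-first-order, and Sunday's run reads 28% at 8.00 min while Saturday's run reads 28% at 3.00 min. The two rates therefore stand, as a reading, in the ratio 2.67.

The bottom is the dispute. The forecaster takes that kind of ratio to mean a loss of initiator of about 0.4 mM, and says of the chains: “The chain count is the guess: between I and I − 0.4.” The forecast is spring, with 112 units in spring and 63 in summer.

I hold instead that each impurity takes one initiator before it can start a chain, so I carry the live charge, c(initiator) − c(impurity), which is 3.16 mM in summer and 0.960 mM in spring. My view expects a rate ratio of 3.24, higher than the reading, and that counts against me. But the ratio rests on two readings that scatter by 2 percentage points, and the runs do not show the number of chains, so I keep my view.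

If the logarithm of free monomer falls in proportion to time and live charge, the fraction left in a flask is Sunday's 28% raised to a power, the time ratio times the live-charge ratio. That power is 0.923 for spring and 3.04 for summer, which leaves 30.9% and 2.09%. My lengths are then 180 in spring and 77.5 in summer, different from the forecast's numbers, though I also choose spring.

The simulation gives spring, with 186 units in spring and 82.0 in summer.

    free monomer + initiator → living end + monomer in chains (k = 0.150 /M/s)
    free monomer + living end → monomer in chains + living end, rate k2*[living end]*[free monomer] (k = 1.80 /M/s)
    initiator → spent initiator A (k = 0.00210 /s)
    initiator + impurity → spent initiator B (k = 140 /M/s)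

The forecaster's view has its ground in the monomer: its 72% and 96% in chains stand near the flask's 69.2% in spring and 97.6% in summer. The two views part on the bottom of the fraction, where the living end at the end is 9.31 × 10⁻⁴ M in spring and 0.00298 M in summer, against live charges of 0.960 mM and 3.16 mM. A neighbouring flask repeats summer's recipe with 0.42 M of free monomer, so its live charge stays 3.16 mM. With 2.09% left, the same reckoning gives 130 units, and the flask gives 135, with 97.9% of the free monomer charged in chains.

(All runs were generated by integration with made-up constants; the scatter is artificial.)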